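**Retrosynthetic overview**

1. The target is an oxolane with ring atoms O1, C2 (4-hydroxyphenyl), C3 (CH3), C4 (CH3) and C5 (trisubstituted aryl), configured 2,3-trans/3,4-cis/4,5-trans, plus a remote (R) benzylic centre in the side chain; the three phenols travel as benzyl ethers, removed last.
2. The C2–aryl bond is cut to an arylzinc and the C2 oxocarbenium ion of the ring (from a sulfone, a lactol and a γ-lactone); the C3 methyl is traced back to C3=CH2, hydrogenated under control of C4.
3. Enabling feature: in the oxolane ring, O1 is flanked by benzylic C5, whose neighbour C4 carries CH3 (an anti-crotylation pattern), and by C2, which can be raised to an acyl carbon while the C3 methyl becomes a methylidene. The ring is therefore a masked α-methylene-γ-butyrolactone, cut in one operation at C4–C5 and O1–C2 into an aryl aldehyde and a 2-(methoxycarbonyl)crotylboronate (catalytic asymmetric allylboration–lactonisation).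
4. The aldehyde comes from formylation of an aryl bromide whose (R) centre is set by iridium-catalysed asymmetric hydrogenation of an (E)-α-methylstilbene, itself built by alkyne carboalumination and cross-coupling; the boronate comes from methyl but-2-ynoate.
5. Ring order: the oxolane is the only ring made (step 6, as the lactone); the benzene rings are bought. The catalyst sets C4 and C5, C4 relays to C3, and C3 relays to C2.

Key step: step 6

Remark (abbreviation): Ar* = 4-(benzyloxy)-3-[(2R)-1-[4-(benzyloxy)phenyl]propan-2-yl]phenyl.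
Remark (assumption): the sense of induction of the chiral catalysts in steps 3 and 6 is assigned by analogy with the parent reactions; the antipodal catalyst would be used if it proved reversed.
Remark (assumption): the five compounds marked as starting materials in the list are taken to be commercially available.

**Step 1**
Reactants: 1 2-(benzyloxy)-5-bromobenzaldehyde
Product: 2 1-(benzyloxy)-4-bromo-2-ethynylbenzene
Conditions: dimethyl (1-diazo-2-oxopropyl)phosphonate, K2CO3, MeOH, 0 °C → rt
Reagents that add atoms: dimethyl (1-diazo-2-oxopropyl)phosphonate, COP(=O)(OC)C(=[N+]=[N-])C(C)=O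
Why: Seyferth–Gilbert homologation with the Ohira–Bestmann reagent should turn the aryl aldehyde into the terminal alkyne under mild base that leaves the aryl bromide and the benzyl ether alone; no stereocentre is formed.

**Step 2**
Reactants: 2 1-(benzyloxy)-4-bromo-2-ethynylbenzene; 3 1-(benzyloxy)-4-iodobenzene
Product: 5 1-(benzyloxy)-2-[(1E)-1-[4-(benzyloxy)phenyl]prop-1-en-2-yl]-4-bromobenzene, via alkenylalane 4 (not isolated)
Conditions: AlMe3 (2.5 equiv), (C5H5)2ZrCl2 (0.25 equiv), CH2Cl2, 0 °C → rt; volatiles removed; then 3, Pd(PPh3)4 (5 mol%), ZnCl2 (0.2 equiv), THF, rt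
Reagents that add atoms: trimethylaluminium, C[Al](C)C
Why: Negishi zirconium-catalysed carboalumination should add CH3 and Al syn across the alkyne with CH3 on the aryl-bearing carbon, and the palladium-catalysed cross-coupling of 4 with the aryl iodide (far faster in oxidative addition than the electron-rich aryl bromide) proceeds with retention, so the (E) geometry is fixed by the syn addition.

**Step 3**
Reactants: 5 1-(benzyloxy)-2-[(1E)-1-[4-(benzyloxy)phenyl]prop-1-en-2-yl]-4-bromobenzene
Product: 6 1-(benzyloxy)-2-[(2R)-1-[4-(benzyloxy)phenyl]propan-2-yl]-4-bromobenzene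
Conditions: H2 (50 bar), [Ir(cod)(L)][B(C6H3-3,5-(CF3)2)4] (1 mol%; L = (S)-4-tert-butyl-2-[2-(di-o-tolylphosphanyl)phenyl]-4,5-dihydro-1,3-oxazole), CH2Cl2, rt
Reagents that add atoms: none
Why: Pfaltz-type iridium–phosphinooxazoline hydrogenation of an unfunctionalised (E)-α-methylstilbene, the benchmark substrate class for these catalysts; the benzylic stereocentre is set by catalyst control of the alkene face, and the aryl bromide and benzyl ethers are not expected to react under these homogeneous conditions.

**Step 4**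
Reactants: 6 1-(benzyloxy)-2-[(2R)-1-[4-(benzyloxy)phenyl]propan-2-yl]-4-bromobenzene
Product: 8 4-(benzyloxy)-3-[(2R)-1-[4-(benzyloxy)phenyl]propan-2-yl]benzaldehyde, via aryllithium 7 (not isolated)
Conditions: n-BuLi, THF, −78 °C; then DMF, −78 → 0 °C; 1 M HCl
Reagents that add atoms: N,N-dimethylformamide, CN(C)C=O
Why: Bromine–lithium exchange followed by Bouveault formylation with DMF; the existing stereocentre is remote from the carbanion and is not touched.

**Step 5**
Reactants: 9 methyl but-2-ynoate; 10 2-(iodomethyl)-4,4,5,5-tetramethyl-1,3,2-dioxaborolane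
Product: 12 methyl (2Z)-2-[(4,4,5,5-tetramethyl-1,3,2-dioxaborolan-2-yl)methyl]but-2-enoate (CH3 trans to CH2B), via α-alumino acrylate 11 (not isolated)
Conditions: i-Bu2AlH, HMPA, THF, 0 °C; then 10, 0 °C → rt
Reagents that add atoms: none
Why: Conjugate hydroalumination of the ynoate with i-Bu2AlH–HMPA delivers H and Al syn, and C-alkylation of 11 by the iodomethylboronate occurs with retention, so CH3 ends trans to CH2B, the geometry that behaves as an (E)-crotylboronate.

**Step 6**
Reactants: 8 4-(benzyloxy)-3-[(2R)-1-[4-(benzyloxy)phenyl]propan-2-yl]benzaldehyde; 12 methyl (2Z)-2-[(4,4,5,5-tetramethyl-1,3,2-dioxaborolan-2-yl)methyl]but-2-enoate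
Product: 14 (4R,5R)-5-Ar*-4-methyl-3-methylideneoxolan-2-one, via borate ester 13 (not isolated)
Conditions: (R)-3,3'-bis(2,4,6-triisopropylphenyl)-1,1'-binaphthyl-2,2'-diyl hydrogen phosphate (10 mol%), 4 Å MS, toluene, 0 °C → rt; then PPTS (20 mol%), 40 °C
Reagents that add atoms: none
Why: Proposed new method: the phosphoric acid is expected to act bifunctionally, its P–OH hydrogen-bonding to a boronate oxygen and its P=O to the formyl hydrogen, so that C4–C5 forms by allyl transfer through a closed chair (Zimmerman–Traxler) transition state to give borate 13, which then closes the oxolane ring by 5-exo-trig acyl substitution of O1 at the ester carbon (O1–C2) with loss of methoxyboronate. The closest known reaction types are the chiral phosphoric acid-catalysed allyl- and crotylboration of aryl aldehydes with pinacol boronates and the acid-catalysed allylboration–lactonisation of 2-(alkoxycarbonyl)allylboronates to α-methylene-γ-butyrolactones; new is the use of the chiral acid with this ester-deactivated boronate. C4 is set by the boronate geometry (CH3 trans to CH2B sits equatorial in the chair, giving the anti adduct and so the 4,5-trans lactone), and C5 by the catalyst, the (R)-acid being expected to direct the allyl group to the Re face of the aldehyde. The step needs enantiofacial control by the catalyst alone, because the existing stereocentre of 8 is remote, and it needs the uncatalysed pathway to be slow, which the low thermal reactivity of ester-substituted allylboronates at ambient temperature should secure. Chemoselectivity is not at issue, since the aldehyde is the only electrophile and the benzyl ethers are inert to the weak acids used.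

**Step 7**
Reactants: 14 (4R,5R)-5-Ar*-4-methyl-3-methylideneoxolan-2-one
Product: 15 (3S,4R,5R)-5-Ar*-3,4-dimethyloxolan-2-one
Conditions: H2 (1 atm), RhCl(PPh3)3 (5 mol%), toluene–EtOH (1:1), rt
Reagents that add atoms: none
Why: Homogeneous hydrogenation with Wilkinson's catalyst reduces the 1,1-disubstituted exocyclic alkene without cleaving benzyl ethers; hydrogen should be delivered to the face of planar C3 opposite the adjacent C4 methyl, so the new C3 methyl ends cis to C4–CH3 (3S) by substrate control.

**Step 8**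
Reactants: 15 (3S,4R,5R)-5-Ar*-3,4-dimethyloxolan-2-one
Product: 16 (3S,4R,5R)-5-Ar*-3,4-dimethyloxolan-2-ol (anomer mixture)
Conditions: i-Bu2AlH (1.1 equiv), CH2Cl2, −78 °C; aq. Rochelle salt
Reagents that add atoms: none
Why: Partial reduction of a γ-lactone by i-Bu2AlH at −78 °C stops at the tetrahedral aluminium hemiacetal, which gives the lactol on work-up without epimerising C3; the new hemiacetal centre is an anomer mixture of no consequence.

**Step 9**
Reactants: 16 (3S,4R,5R)-5-Ar*-3,4-dimethyloxolan-2-ol (anomer mixture)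
Product: 17 (3S,4R,5R)-2-(benzenesulfonyl)-5-Ar*-3,4-dimethyloxolane (anomer mixture)
Conditions: PhSO2H, CaCl2, CH2Cl2, rt
Reagents that add atoms: benzenesulfinic acid, OS(=O)c1ccccc1
Why: Ley's condensation of a lactol with benzenesulfinic acid (CaCl2 as desiccant) gives the 2-benzenesulfonyl cyclic ether, a stable oxocarbenium precursor; C2 is again an anomer mixture that converges in the next step.

**Step 10**
Reactants: 17 (3S,4R,5R)-2-(benzenesulfonyl)-5-Ar*-3,4-dimethyloxolane (anomer mixture); 18 [4-(benzyloxy)phenyl]magnesium bromide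
Product: 21 (2S,3S,4R,5R)-2-[4-(benzyloxy)phenyl]-5-Ar*-3,4-dimethyloxolane, via arylzinc bromide 19 (not isolated), via oxocarbenium ion 20 (not isolated)
Conditions: 18 (2 equiv), ZnBr2 (2.2 equiv), THF, 0 °C → rt
Reagents that add atoms: none
Why: Ley-type substitution of a 2-sulfonyl cyclic ether by an arylzinc: the zinc halide ionises the sulfone to oxocarbenium ion 20, whose favoured envelope (C4–CH3 and C5–aryl pseudoequatorial, C3–CH3 pseudoaxial) should be attacked by 19 on the inside face, anti to the C3 methyl, so the C2 aryl ends trans to C3–CH3 and cis to the C5 aryl (2S), which is also the thermodynamically preferred arrangement.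

**Step 11**
Reactants: 21 (2S,3S,4R,5R)-2-[4-(benzyloxy)phenyl]-5-Ar*-3,4-dimethyloxolane
Product: 22 4-[(2S,3S,4R,5R)-5-{4-hydroxy-3-[(2R)-1-(4-hydroxyphenyl)propan-2-yl]phenyl}-3,4-dimethyloxolan-2-yl]phenol
Conditions: H2 (1 atm), 10% Pd/C, EtOAc–MeOH, rt
Reagents that add atoms: none
Why: Hydrogenolysis of the three benzyl aryl ethers under neutral conditions at ambient pressure; O-benzyl cleavage is expected to outpace hydrogenolysis of the ring benzylic C–O bonds, and no stereocentre is touched.

**Compound list**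

1 | 2-(benzyloxy)-5-bromobenzaldehyde | O=Cc1cc(Br)ccc1OCc1ccccc1 | starting material
2 | 1-(benzyloxy)-4-bromo-2-ethynylbenzene | C#Cc1cc(Br)ccc1OCc1ccccc1 | intermediate
3 | 1-(benzyloxy)-4-iodobenzene | Ic1ccc(OCc2ccccc2)cc1 | starting material
4 | [(1E)-2-[2-(benzyloxy)-5-bromophenyl]prop-1-en-1-yl]dimethylalumane | C/C(=C\[Al](C)C)c1cc(Br)ccc1OCc1ccccc1 | intermediate
5 | 1-(benzyloxy)-2-[(1E)-1-[4-(benzyloxy)phenyl]prop-1-en-2-yl]-4-bromobenzene | C/C(=C\c1ccc(OCc2ccccc2)cc1)c1cc(Br)ccc1OCc1ccccc1 | intermediate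
6 | 1-(benzyloxy)-2-[(2R)-1-[4-(benzyloxy)phenyl]propan-2-yl]-4-bromobenzene | Brc1ccc(OCc2ccccc2)c([C@H](C)Cc2ccc(OCc3ccccc3)cc2)c1 | intermediate
7 | {4-(benzyloxy)-3-[(2R)-1-[4-(benzyloxy)phenyl]propan-2-yl]phenyl}lithium | [Li]c1ccc(OCc2ccccc2)c([C@H](C)Cc2ccc(OCc3ccccc3)cc2)c1 | intermediate
8 | 4-(benzyloxy)-3-[(2R)-1-[4-(benzyloxy)phenyl]propan-2-yl]benzaldehyde | O=Cc1ccc(OCc2ccccc2)c([C@H](C)Cc2ccc(OCc3ccccc3)cc2)c1 | intermediate
9 | methyl but-2-ynoate | CC#CC(=O)OC | starting material
10 | 2-(iodomethyl)-4,4,5,5-tetramethyl-1,3,2-dioxaborolane | ICB1OC(C)(C)C(C)(C)O1 | starting material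
11 | methyl (2E)-2-[bis(2-methylpropyl)alumanyl]but-2-enoate | C/C=C(/[Al](CC(C)C)CC(C)C)C(=O)OC | intermediate
12 | methyl (2Z)-2-[(4,4,5,5-tetramethyl-1,3,2-dioxaborolan-2-yl)methyl]but-2-enoate | C/C=C(/CB1OC(C)(C)C(C)(C)O1)C(=O)OC | intermediate
13 | methyl (3R,4R)-4-Ar*-3-methyl-2-methylidene-4-[(4,4,5,5-tetramethyl-1,3,2-dioxaborolan-2-yl)oxy]butanoate | C=C(C(=O)OC)[C@@H](C)[C@@H](OB1OC(C)(C)C(C)(C)O1)c1ccc(OCc2ccccc2)c([C@H](C)Cc2ccc(OCc3ccccc3)cc2)c1 | intermediate
14 | (4R,5R)-5-Ar*-4-methyl-3-methylideneoxolan-2-one | C[C@@H]1C(=C)C(=O)O[C@H]1c1ccc(OCc2ccccc2)c([C@H](C)Cc2ccc(OCc3ccccc3)cc2)c1 | intermediate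
15 | (3S,4R,5R)-5-Ar*-3,4-dimethyloxolan-2-one | C[C@@H]1[C@H](C)C(=O)O[C@H]1c1ccc(OCc2ccccc2)c([C@H](C)Cc2ccc(OCc3ccccc3)cc2)c1 | intermediate
16 | (3S,4R,5R)-5-Ar*-3,4-dimethyloxolan-2-ol (anomer mixture) | C[C@@H]1[C@H](C)C(O)O[C@H]1c1ccc(OCc2ccccc2)c([C@H](C)Cc2ccc(OCc3ccccc3)cc2)c1 | intermediate
17 | (3S,4R,5R)-2-(benzenesulfonyl)-5-Ar*-3,4-dimethyloxolane (anomer mixture) | C[C@@H]1[C@H](C)C(S(=O)(=O)c2ccccc2)O[C@H]1c1ccc(OCc2ccccc2)c([C@H](C)Cc2ccc(OCc3ccccc3)cc2)c1 | intermediate
18 | [4-(benzyloxy)phenyl]magnesium bromide | Br[Mg]c1ccc(OCc2ccccc2)cc1 | starting material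
19 | [4-(benzyloxy)phenyl]zinc bromide | Br[Zn]c1ccc(OCc2ccccc2)cc1 | intermediate
20 | C2 oxocarbenium ion of the (3S,4R,5R)-5-Ar*-3,4-dimethyloxolane ring, as its benzenesulfinate ion pair | C[C@@H]1[C@H](C)C=[O+][C@H]1c1ccc(OCc2ccccc2)c([C@H](C)Cc2ccc(OCc3ccccc3)cc2)c1.[O-]S(=O)c1ccccc1 | intermediate
21 | (2S,3S,4R,5R)-2-[4-(benzyloxy)phenyl]-5-Ar*-3,4-dimethyloxolane | C[C@@H]1[C@H](C)[C@@H](c2ccc(OCc3ccccc3)cc2)O[C@H]1c1ccc(OCc2ccccc2)c([C@H](C)Cc2ccc(OCc3ccccc3)cc2)c1 | intermediate
22 | 4-[(2S,3S,4R,5R)-5-{4-hydroxy-3-[(2R)-1-(4-hydroxyphenyl)propan-2-yl]phenyl}-3,4-dimethyloxolan-2-yl]phenol | C[C@@H]1[C@H](C)[C@@H](c2ccc(O)cc2)O[C@H]1c1ccc(O)c([C@H](C)Cc2ccc(O)cc2)c1 | target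

**Step count and risks**

Total step count: 11. Longest linear sequence: 10 steps (steps 1–4 and 6–11).

Steps most likely to fail:

1. Step 6 (proposed new method). The weak chiral acid may activate the ester-deactivated boronate too little, so that allyl transfer is slow, or may discriminate the aldehyde faces poorly; forcing with stronger acid risks ionisation of the electron-rich benzylic C5–O bond. Fallback with known chemistry, setting out from 8 and returning at 14: (2S)-but-3-yn-2-yl methanesulfonate F1 (from the commercial alcohol, MsCl, Et3N) is treated with Pd(OAc)2, PPh3 and Et2Zn in THF at −20 °C in the presence of 8 (Marshall propargylation). Anti SN2' palladation and transmetalation give the transient allenylzinc, ethyl[(aR)-buta-1,2-dien-1-yl]zinc F2, which adds through a cyclic SE2' transition state to give the anti homopropargylic alcohol (1R,2R)-1-Ar*-2-methylbut-3-yn-1-ol F3, with net inversion at the methyl-bearing carbon. Palladium-catalysed cyclocarbonylation of F3 (PdCl2, SnCl2, PPh3, CO 7 atm, MeCN, 75 °C) then closes the α-methylene lactone 14.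

2. Step 10. The oxocarbenium ion may lose the C3 proton (elimination towards the dihydrofuran, which would also erase C3), or the arylzinc may attack from the wrong face. Fallback, setting out from 15 and returning at 21: [4-(benzyloxy)phenyl]lithium F4 (from 1-(benzyloxy)-4-bromobenzene and n-BuLi, THF, −78 °C) is added to lactone 15 and quenched cold with AcOH to give hemiketal (3S,4R,5R)-2-[4-(benzyloxy)phenyl]-5-Ar*-3,4-dimethyloxolan-2-ol F5. Ionic hydrogenation (Et3SiH, BF3·OEt2, CH2Cl2, −78 °C) should give mainly the 2,3-cis oxolane (2R,3S,4R,5R)-2-[4-(benzyloxy)phenyl]-5-Ar*-3,4-dimethyloxolane F6 by inside attack of hydride. F6 is then equilibrated (BF3·OEt2 cat., CH2Cl2, 0 °C) through reversible ionisation of the 4-alkoxybenzylic C2–O1 bond to the more stable 2,3-trans isomer 21, a sequence with precedent in this lignan class.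

3. Step 7. Facial selectivity of hydrogen delivery may be poor because the C5 aryl lies on the face opposite the C4 methyl, or a rhodium hydride may move the exocyclic double bond into the ring, which would erase C4. Fallback, setting out from 14 and returning at 15: conjugate reduction with LiBH(s-Bu)3 (THF, −78 °C) gives the lithium enolate, lithium (4R,5R)-5-Ar*-3,4-dimethyl-4,5-dihydrofuran-2-olate F7, which is protonated kinetically at −78 °C with AcOH on the face opposite the C4 methyl. The stereo-determining event is thus enolate protonation instead of metal-hydride insertion, and no alkene migration is possible.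

Further compounds
F1 | step 6 | (2S)-but-3-yn-2-yl methanesulfonate | C[C@H](OS(C)(=O)=O)C#C
F2 | step 6 | ethyl[(aR)-buta-1,2-dien-1-yl]zinc | [H]C([Zn]CC)=[C@@]=C([H])C
F3 | step 6 | (1R,2R)-1-{4-(benzyloxy)-3-[(2R)-1-[4-(benzyloxy)phenyl]propan-2-yl]phenyl}-2-methylbut-3-yn-1-ol | C#C[C@@H](C)[C@@H](O)c1ccc(OCc2ccccc2)c([C@H](C)Cc2ccc(OCc3ccccc3)cc2)c1
F4 | step 10 | [4-(benzyloxy)phenyl]lithium | [Li]c1ccc(OCc2ccccc2)cc1
F5 | step 10 | (3S,4R,5R)-2-[4-(benzyloxy)phenyl]-5-{4-(benzyloxy)-3-[(2R)-1-[4-(benzyloxy)phenyl]propan-2-yl]phenyl}-3,4-dimethyloxolan-2-ol | C[C@@H]1[C@H](C)C(O)(c2ccc(OCc3ccccc3)cc2)O[C@H]1c1ccc(OCc2ccccc2)c([C@H](C)Cc2ccc(OCc3ccccc3)cc2)c1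
F6 | step 10 | (2R,3S,4R,5R)-2-[4-(benzyloxy)phenyl]-5-{4-(benzyloxy)-3-[(2R)-1-[4-(benzyloxy)phenyl]propan-2-yl]phenyl}-3,4-dimethyloxolane | C[C@@H]1[C@H](C)[C@H](c2ccc(OCc3ccccc3)cc2)O[C@H]1c1ccc(OCc2ccccc2)c([C@H](C)Cc2ccc(OCc3ccccc3)cc2)c1
F7 | step 7 | lithium (4R,5R)-5-{4-(benzyloxy)-3-[(2R)-1-[4-(benzyloxy)phenyl]propan-2-yl]phenyl}-3,4-dimethyl-4,5-dihydrofuran-2-olate | C[C@@H]1C(C)=C(O[Li])O[C@H]1c1ccc(OCc2ccccc2)c([C@H](C)Cc2ccc(OCc3ccccc3)cc2)c1
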